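## Retrosynthetic overview

1. Target ⇐ hydrogenolysis of two benzyl ethers and LiAlH4 opening of an all-trans aryltetralin lactone.
2. Carbocyclic ring (ring B, formed last) ⇐ Friedel–Crafts closure of the C1–C8a bond from a benzylic carbinol. The butanolide ring is formed first.
3. Carbinol ⇐ intermolecular aldol of the lithium enolate of an (S)-β-(arylmethyl)-γ-butyrolactone with O-benzylvanillin (key C1–C2 bond).
4. (S)-Lactone ⇐ auxiliary-controlled alkylation of an N-(3-arylpropanoyl)oxazolidinone with tert-butyl bromoacetate, reduction, lactonisation (sets C3, which relays to C2 and C1).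
5. 3-Arylpropanoic acid ⇐ Wittig and conjugate reduction on 4-(benzyloxy)-2,3-dimethoxybenzaldehyde ⇐ 2,3,4-trihydroxybenzaldehyde.

Assumption: atom labels C1–C8a are the tetralin numbering of the target (C1 carries the aryl group), whose configuration reads (1R,2S,3S), all-trans; compound numbers follow the forward steps.

## Route

Step 1
Reactants: 1 2,3,4-trihydroxybenzaldehyde
Product: 2 4-(benzyloxy)-2,3-dihydroxybenzaldehyde
Conditions: BnBr (1.05 equiv), NaHCO3, NaI (cat), DMF, 40 °C
Reagents that add atoms: benzyl bromide, BrCc1ccccc1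
Why: Williamson etherification under weak-base control, in which NaHCO3 ionises only the most acidic phenol (the 4-OH para to the formyl group, the 2-OH being hydrogen-bonded to C=O and the 3-OH not conjugated to it), so a single benzyl group goes onto O-4.

Step 2
Reactants: 2 4-(benzyloxy)-2,3-dihydroxybenzaldehyde
Product: 3 4-(benzyloxy)-2,3-dimethoxybenzaldehyde
Conditions: MeI (3 equiv), K2CO3, DMF, 50 °C
Reagents that add atoms: iodomethane, CI
Why: Williamson methylation of both remaining phenols with excess MeI and K2CO3 in DMF is forcing enough for the chelated 2-OH and leaves the aldehyde and the benzyl ether untouched.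

Step 3
Reactants: 3 4-(benzyloxy)-2,3-dimethoxybenzaldehyde; 4 ethyl (triphenylphosphoranylidene)acetate
Product: 5 ethyl (2E)-3-[4-(benzyloxy)-2,3-dimethoxyphenyl]prop-2-enoate
Conditions: PhMe, 90 °C
Reagents that add atoms: none
Why: Wittig olefination with a stabilised ylide gives the E-cinnamate cleanly, and the alkene geometry is immaterial because the double bond is saturated in the next step.

Step 4
Reactants: 5 ethyl (2E)-3-[4-(benzyloxy)-2,3-dimethoxyphenyl]prop-2-enoate
Product: 6 ethyl 3-[4-(benzyloxy)-2,3-dimethoxyphenyl]propanoate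
Conditions: NaBH4, NiCl2·6H2O (0.2 equiv), MeOH/THF, 0 °C
Reagents that add atoms: none
Why: Nickel boride generated from NiCl2 and NaBH4 performs a conjugate reduction of the cinnamate C=C without hydrogenolysing the aryl benzyl ether or reducing the ester.

Step 5
Reactants: 6 ethyl 3-[4-(benzyloxy)-2,3-dimethoxyphenyl]propanoate
Product: 7 3-[4-(benzyloxy)-2,3-dimethoxyphenyl]propanoic acid
Conditions: LiOH·H2O, THF/MeOH/H2O, rt; then 1 M HCl
Reagents that add atoms: lithium hydroxide, [Li+].[OH-]
Why: Saponification of an unhindered ethyl ester is quantitative and no other group in the molecule is base-labile.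

Step 6
Reactants: 7 3-[4-(benzyloxy)-2,3-dimethoxyphenyl]propanoic acid; 8 (4R)-4-benzyl-1,3-oxazolidin-2-one
Product: 10 (4R)-4-benzyl-3-{3-[4-(benzyloxy)-2,3-dimethoxyphenyl]propanoyl}-1,3-oxazolidin-2-one, via mixed pivalic anhydride 9 (not isolated)
Conditions: PivCl, Et3N, THF, −20 °C; then 8, LiCl, −20 °C to rt
Reagents that add atoms: pivaloyl chloride, CC(C)(C)C(Cl)=O (its acyl group is carried by 9 only and leaves before 10)
Why: N-Acylation of the Evans auxiliary through the mixed anhydride, which the LiCl-activated oxazolidinone attacks at the unhindered acyl carbon and not at the pivaloyl carbon.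

Step 7
Reactants: 10 (4R)-4-benzyl-3-{3-[4-(benzyloxy)-2,3-dimethoxyphenyl]propanoyl}-1,3-oxazolidin-2-one; 11 tert-butyl bromoacetate
Product: 13 tert-butyl (3S)-4-[(4R)-4-benzyl-2-oxo-1,3-oxazolidin-3-yl]-3-{[4-(benzyloxy)-2,3-dimethoxyphenyl]methyl}-4-oxobutanoate, via sodium Z-enolate 12 (not isolated)
Conditions: NaN(SiMe3)2, THF, −78 °C; then 11, −78 to −45 °C
Reagents that add atoms: sodium bis(trimethylsilyl)amide, C[Si](C)(C)[N-][Si](C)(C)C.[Na+] (its sodium is carried by 12 only)
Why: Evans asymmetric alkylation, in which the chelated Z-enolate is attacked by the reactive bromoacetate on the face opposite the C4 benzyl group of the (R)-auxiliary, setting the new stereocentre as S (the future C3 of the target) with high diastereoselectivity.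

Step 8
Reactants: 13 tert-butyl (3S)-4-[(4R)-4-benzyl-2-oxo-1,3-oxazolidin-3-yl]-3-{[4-(benzyloxy)-2,3-dimethoxyphenyl]methyl}-4-oxobutanoate
Product: 14 tert-butyl (3S)-3-{[4-(benzyloxy)-2,3-dimethoxyphenyl]methyl}-4-hydroxybutanoate
Conditions: LiBH4, MeOH (1.1 equiv), THF, 0 °C
Reagents that add atoms: none
Why: Reductive cleavage of the N-acyl oxazolidinone by LiBH4 is much faster than reduction of the hindered tert-butyl ester, so the primary alcohol and the recoverable auxiliary are released without touching the stereocentre.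

Step 9
Reactants: 14 tert-butyl (3S)-3-{[4-(benzyloxy)-2,3-dimethoxyphenyl]methyl}-4-hydroxybutanoate
Product: 15 (4S)-4-{[4-(benzyloxy)-2,3-dimethoxyphenyl]methyl}oxolan-2-one
Conditions: TsOH·H2O (10 mol %), PhMe, 80 °C
Reagents that add atoms: none
Why: Acid-catalysed lactonisation of a γ-hydroxy tert-butyl ester closes the five-membered ring with loss of isobutene and water, and the non-enolisable stereocentre is retained.

Step 10
Reactants: 15 (4S)-4-{[4-(benzyloxy)-2,3-dimethoxyphenyl]methyl}oxolan-2-one; 16 4-(benzyloxy)-3-methoxybenzaldehyde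
Product: 18 (3R,4S)-3-{[4-(benzyloxy)-3-methoxyphenyl](hydroxy)methyl}-4-{[4-(benzyloxy)-2,3-dimethoxyphenyl]methyl}oxolan-2-one (both carbinol epimers), via lithium enolate 17 (not isolated)
Conditions: LiN(SiMe3)2, THF, −78 °C; then 16, −78 °C; AcOH quench at −78 °C
Reagents that add atoms: lithium bis(trimethylsilyl)amide, C[Si](C)(C)[N-][Si](C)(C)C.[Li+] (its lithium is carried by 17 only)
Why: Intermolecular aldol addition of the lactone enolate takes place anti to the C4 arylmethyl group, which sets the new ring stereocentre trans (3R, the future C2 of the target), while the carbinol centre forms as an epimer mixture that converges in the next step.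

Step 11
Reactants: 18 (3R,4S)-3-{[4-(benzyloxy)-3-methoxyphenyl](hydroxy)methyl}-4-{[4-(benzyloxy)-2,3-dimethoxyphenyl]methyl}oxolan-2-one (both carbinol epimers)
Product: 19 (3aS,9R,9aS)-7-(benzyloxy)-9-[4-(benzyloxy)-3-methoxyphenyl]-5,6-dimethoxy-3a,4,9,9a-tetrahydronaphtho[2,3-c]furan-1(3H)-one
Conditions: CF3CO2H, CH2Cl2, 0 °C to rt
Reagents that add atoms: none
Why: Intramolecular Friedel–Crafts alkylation, in which acid ionises the para-alkoxy-stabilised benzylic alcohol and the only free ortho carbon of the trioxygenated ring (para to its 3-methoxy group) closes the six-membered ring through a chair-like transition state with the aryl group pseudo-equatorial, so both carbinol epimers give the 1,2-trans product (9R, the C1 of the target).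

Step 12
Reactants: 19 (3aS,9R,9aS)-7-(benzyloxy)-9-[4-(benzyloxy)-3-methoxyphenyl]-5,6-dimethoxy-3a,4,9,9a-tetrahydronaphtho[2,3-c]furan-1(3H)-one
Product: 20 [(1R,2S,3S)-7-(benzyloxy)-1-[4-(benzyloxy)-3-methoxyphenyl]-3-(hydroxymethyl)-5,6-dimethoxy-1,2,3,4-tetrahydronaphthalen-2-yl]methanol
Conditions: LiAlH4, THF, 0 °C to rt
Reagents that add atoms: none
Why: Hydride reduction of the lactone to the 1,4-diol is faster than enolisation, so all three stereocentres are retained, and aryl benzyl and methyl ethers are inert to LiAlH4.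

Step 13
Reactants: 20 [(1R,2S,3S)-7-(benzyloxy)-1-[4-(benzyloxy)-3-methoxyphenyl]-3-(hydroxymethyl)-5,6-dimethoxy-1,2,3,4-tetrahydronaphthalen-2-yl]methanol
Product: 21 (6S,7S,8R)-8-(4-hydroxy-3-methoxyphenyl)-6,7-bis(hydroxymethyl)-3,4-dimethoxy-5,6,7,8-tetrahydronaphthalen-2-ol
Conditions: H2 (1 atm), Pd/C (10 wt %), EtOAc/MeOH, rt
Reagents that add atoms: none
Why: Catalytic hydrogenolysis cleaves both O-benzyl ethers while the benzylic C–C bonds, the methyl ethers and the alcohols are unaffected and no stereocentre is touched.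

## Compound list

1 | 2,3,4-trihydroxybenzaldehyde | O=Cc1ccc(O)c(O)c1O | starting material
2 | 4-(benzyloxy)-2,3-dihydroxybenzaldehyde | O=Cc1ccc(OCc2ccccc2)c(O)c1O | intermediate
3 | 4-(benzyloxy)-2,3-dimethoxybenzaldehyde | COc1c(OC)c(OCc2ccccc2)ccc1C=O | intermediate
4 | ethyl (triphenylphosphoranylidene)acetate | CCOC(=O)C=P(c1ccccc1)(c1ccccc1)c1ccccc1 | starting material
5 | ethyl (2E)-3-[4-(benzyloxy)-2,3-dimethoxyphenyl]prop-2-enoate | CCOC(=O)/C=C/c1ccc(OCc2ccccc2)c(OC)c1OC | intermediate
6 | ethyl 3-[4-(benzyloxy)-2,3-dimethoxyphenyl]propanoate | CCOC(=O)CCc1ccc(OCc2ccccc2)c(OC)c1OC | intermediate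
7 | 3-[4-(benzyloxy)-2,3-dimethoxyphenyl]propanoic acid | OC(=O)CCc1ccc(OCc2ccccc2)c(OC)c1OC | intermediate
8 | (4R)-4-benzyl-1,3-oxazolidin-2-one | O=C1N[C@H](Cc2ccccc2)CO1 | starting material
9 | mixed anhydride of 7 and pivalic acid (formed in the flask) | CC(C)(C)C(=O)OC(=O)CCc1ccc(OCc2ccccc2)c(OC)c1OC | intermediate
10 | (4R)-4-benzyl-3-{3-[4-(benzyloxy)-2,3-dimethoxyphenyl]propanoyl}-1,3-oxazolidin-2-one | COc1c(OC)c(OCc2ccccc2)ccc1CCC(=O)N1C(=O)OC[C@H]1Cc1ccccc1 | intermediate
11 | tert-butyl bromoacetate | CC(C)(C)OC(=O)CBr | starting material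
12 | sodium Z-enolate of 10 (formed in the flask) | COc1c(OC)c(OCc2ccccc2)ccc1C/C=C(\[O-])N1C(=O)OC[C@H]1Cc1ccccc1.[Na+] | intermediate
13 | tert-butyl (3S)-4-[(4R)-4-benzyl-2-oxo-1,3-oxazolidin-3-yl]-3-{[4-(benzyloxy)-2,3-dimethoxyphenyl]methyl}-4-oxobutanoate | COc1c(OC)c(OCc2ccccc2)ccc1C[C@@H](CC(=O)OC(C)(C)C)C(=O)N1C(=O)OC[C@H]1Cc1ccccc1 | intermediate
14 | tert-butyl (3S)-3-{[4-(benzyloxy)-2,3-dimethoxyphenyl]methyl}-4-hydroxybutanoate | COc1c(OC)c(OCc2ccccc2)ccc1C[C@@H](CC(=O)OC(C)(C)C)CO | intermediate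
15 | (4S)-4-{[4-(benzyloxy)-2,3-dimethoxyphenyl]methyl}oxolan-2-one | COc1c(OC)c(OCc2ccccc2)ccc1C[C@@H]1COC(=O)C1 | intermediate
16 | 4-(benzyloxy)-3-methoxybenzaldehyde (O-benzylvanillin) | COc1cc(C=O)ccc1OCc1ccccc1 | starting material
17 | lithium enolate of 15 (formed in the flask) | COc1c(OC)c(OCc2ccccc2)ccc1C[C@@H]1COC([O-])=C1.[Li+] | intermediate
18 | (3R,4S)-3-{[4-(benzyloxy)-3-methoxyphenyl](hydroxy)methyl}-4-{[4-(benzyloxy)-2,3-dimethoxyphenyl]methyl}oxolan-2-one, both epimers at the carbinol carbon | COc1c(OC)c(OCc2ccccc2)ccc1C[C@@H]1COC(=O)[C@H]1C(O)c1ccc(OCc2ccccc2)c(OC)c1 | intermediate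
19 | (3aS,9R,9aS)-7-(benzyloxy)-9-[4-(benzyloxy)-3-methoxyphenyl]-5,6-dimethoxy-3a,4,9,9a-tetrahydronaphtho[2,3-c]furan-1(3H)-one | COc1cc([C@@H]2c3cc(OCc4ccccc4)c(OC)c(OC)c3C[C@H](CO5)[C@H]2C5=O)ccc1OCc1ccccc1 | intermediate
20 | [(1R,2S,3S)-7-(benzyloxy)-1-[4-(benzyloxy)-3-methoxyphenyl]-3-(hydroxymethyl)-5,6-dimethoxy-1,2,3,4-tetrahydronaphthalen-2-yl]methanol | COc1cc([C@@H]2c3cc(OCc4ccccc4)c(OC)c(OC)c3C[C@H](CO)[C@H]2CO)ccc1OCc1ccccc1 | intermediate
21 | (6S,7S,8R)-8-(4-hydroxy-3-methoxyphenyl)-6,7-bis(hydroxymethyl)-3,4-dimethoxy-5,6,7,8-tetrahydronaphthalen-2-ol | COc1cc([C@@H]2c3cc(O)c(OC)c(OC)c3C[C@H](CO)[C@H]2CO)ccc1O | target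

## Step count and risk

Total step count: 13. Longest linear sequence: 13 steps (1 to 21); compounds 4, 8, 11 and 16 are bought.

The three steps most likely to fail:

**Step 1 (regioselective mono-benzylation).** The risk is benzylation at O-2 or O-3, or double alkylation. The fallback sets out from 1. The 2,3-diol is tied up with Na2B4O7·10H2O in aqueous NaOH as the sodium 2,3-O-borate complex of 1 F1. The only free phenoxide (O-4) is then alkylated with BnBr (EtOH co-solvent, 40 °C) to give the sodium 2,3-O-borate complex of 2 F2. Dilute HCl in the work-up hydrolyses the borate, and the route is rejoined at 2.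

**Step 10 (aldol).** The risk is retro-aldol or incomplete conversion with the electron-rich aldehyde. The fallback sets out from 15. Enolisation with LiN(SiMe3)2 and trapping with Me3SiCl at −78 °C gives the trimethylsilyl ketene acetal of 15 F3, which is isolated. It is then combined with 16 in a Mukaiyama aldol under BF3·OEt2 in CH2Cl2 at −78 °C. This addition is irreversible and again occurs anti to the C4 substituent. Acidic aqueous work-up removes silicon, and the route is rejoined at 18.

**Step 11 (Friedel–Crafts ring closure).** The closing position is para to a methoxy group flanked on both sides, and the product is a strained trans-fused lactone. Closure may therefore be slow enough for elimination to an arylidene lactone or intermolecular arylation to compete. The fallback sets out from 18 and reverses the order of reduction and cyclisation. LiAlH4 (THF, 0 °C) gives (2S,3S)-2-{[4-(benzyloxy)-3-methoxyphenyl](hydroxy)methyl}-3-{[4-(benzyloxy)-2,3-dimethoxyphenyl]methyl}butane-1,4-diol F4. Treatment with CF3CO2H in CH2Cl2 (or BF3·OEt2) then ionises the benzylic alcohol. The cation is stored reversibly as the 2-aryl tetrahydrofuran ether [(3S,4S)-2-[4-(benzyloxy)-3-methoxyphenyl]-4-{[4-(benzyloxy)-2,3-dimethoxyphenyl]methyl}oxolan-3-yl]methanol F5. This ether re-opens under the acid and funnels, free of lactone strain, to the all-trans tetralin. The route is rejoined at 20, bypassing 19.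

## Further compounds

F1 | step 1 | sodium 2,3-O-borate complex of 1 | [Na+].O=Cc1ccc(O)c2O[B-](O)(O)Oc12
F2 | step 1 | sodium 2,3-O-borate complex of 2 | [Na+].O=Cc1ccc(OCc3ccccc3)c2O[B-](O)(O)Oc12
F3 | step 10 | {[(4S)-4-{[4-(benzyloxy)-2,3-dimethoxyphenyl]methyl}-4,5-dihydrofuran-2-yl]oxy}trimethylsilane (silyl ketene acetal of 15) | COc1c(OC)c(OCc2ccccc2)ccc1C[C@@H]1COC(O[Si](C)(C)C)=C1
F4 | step 11 | (2S,3S)-2-{[4-(benzyloxy)-3-methoxyphenyl](hydroxy)methyl}-3-{[4-(benzyloxy)-2,3-dimethoxyphenyl]methyl}butane-1,4-diol, both carbinol epimers | COc1c(OC)c(OCc2ccccc2)ccc1C[C@H](CO)[C@@H](CO)C(O)c1ccc(OCc2ccccc2)c(OC)c1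
F5 | step 11 | [(3S,4S)-2-[4-(benzyloxy)-3-methoxyphenyl]-4-{[4-(benzyloxy)-2,3-dimethoxyphenyl]methyl}oxolan-3-yl]methanol, both epimers at C2 | COc1c(OC)c(OCc2ccccc2)ccc1C[C@@H]1COC(c2ccc(OCc3ccccc3)c(OC)c2)[C@@H]1CO
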